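**Plan** (numbering: C1 ketone, C2=C3 with methyl on C3, cyclobutane C4–C5–C11–C10, C6 gem-dimethyl, C7 O-methacryloyl, C8 methylene, C9 O-isobutyryl, C10 quaternary methyl carbon)
1. Retrosynthesis cuts the two acyl–oxygen bonds, then the cyclobutane bond C10–C11 (C11 enol ether onto a C9–C10 epoxide), then C5–C11 and C3–C4 together (Diels–Alder), and last the C4=C5 alkene (ring-closing metathesis) and the C6–C7 bond (reverse prenylation) of the seven-membered dienophile.
2. Enabling feature: ring C1–C2–C3–C4–C5–C11 is the [4+2] adduct of a 2-silyloxypenta-1,3-diene (C11=C1–C2=C3) across C4=C5 of a cyclohept-2-enone whose carbonyl is C10 and whose β-carbon C5 adjoins gem-dimethyl C6. The adduct keeps C1 masked as a silyl enol ether, so only the C10 ketone is free to become the C9=C10 methyl alkene.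
3. Forward order of rings: seven-membered (metathesis), six-membered (Diels–Alder), four-membered (epoxide opening at C10); then C9 is reset through the ketone and the two esters are put on.
4. Stereochemistry: C7 from a Brown reverse prenylboration; C4/C5 from suprafacial cycloaddition anti to the C7 silyl ether; C10/C11 from the cage-forming epoxide opening; C9 from Evans–Tishchenko hydride delivery by the C7 hydroxyl (1,3-anti), which also places the methacrylate on O7.

Key step: step 7

Assumption: the prenyl analogue of the allylborane made from (+)-α-pinene attacks the same aldehyde face as the parent allyl reagent, which corresponds to the (R) carbinol here.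
Face labels for bicyclic and tricyclic compounds: α is the face of the seven-membered ring carrying H-4, H-5 and the C7 oxygen; β is the face carrying C3 and C11.

**Step 1**
Reactants: 1 methyl 4-oxobutanoate; 2 3-methylbuta-1,2-diene
Product: 5 (R)-5-(2-methylbut-3-en-2-yl)dihydrofuran-2(3H)-one, via prenylborane 3 (not isolated), via hydroxy ester 4 (not isolated)
Conditions: (−)-(Ipc)2BH [from (+)-α-pinene], 2, THF, −25 °C; 1, −78 °C; NaBO3·4H2O, H2O, rt; PPTS (cat.), CH2Cl2, rt
Reagents that add atoms: none
Why: Brown allylboration with the γ,γ-dimethylallylborane runs through a closed chair transition state with allylic transposition, so the CMe2–CH=CH2 unit is joined at the aldehyde carbon and the pinene-derived ligands set C7 as (R); the γ-hydroxy ester then lactonises.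

**Step 2**
Reactants: 5 (R)-5-(2-methylbut-3-en-2-yl)dihydrofuran-2(3H)-one
Product: 6 (R)-4-hydroxy-N-methoxy-N,5,5-trimethylhept-6-enamide
Conditions: MeNH(OMe)·HCl, AlMe3, CH2Cl2, 0 °C → rt; dilute HCl work-up
Reagents that add atoms: N,O-dimethylhydroxylamine hydrochloride, CNOC.Cl
Why: Aluminium-amide aminolysis of a γ-lactone to the Weinreb amide is standard and does not touch the carbinol centre.

**Step 3**
Reactants: 6 (R)-4-hydroxy-N-methoxy-N,5,5-trimethylhept-6-enamide
Product: 7 (R)-4-(tert-butyldimethylsilyloxy)-N-methoxy-N,5,5-trimethylhept-6-enamide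
Conditions: TBSOTf, 2,6-lutidine, CH2Cl2, −78 → 0 °C
Reagents that add atoms: tert-butyldimethylsilyl triflate, CC(C)(C)[Si](C)(C)OS(=O)(=O)C(F)(F)F
Why: Silyl triflate silylation copes with the neopentylic secondary alcohol and, done at once, prevents relactonisation.

**Step 4**
Reactants: 7 (R)-4-(tert-butyldimethylsilyloxy)-N-methoxy-N,5,5-trimethylhept-6-enamide
Product: 8 (R)-6-(tert-butyldimethylsilyloxy)-7,7-dimethylnona-1,8-dien-3-one
Conditions: CH2=CHMgBr, THF, −78 → 0 °C; inverse quench into cold aq. NH4Cl
Reagents that add atoms: vinylmagnesium bromide, C=C[Mg]Br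
Why: Weinreb ketone synthesis: the chelated tetrahedral intermediate stops at mono-addition and releases the vinyl ketone only on work-up.

**Step 5**
Reactants: 8 (R)-6-(tert-butyldimethylsilyloxy)-7,7-dimethylnona-1,8-dien-3-one
Product: 9 (R)-5-(tert-butyldimethylsilyloxy)-4,4-dimethylcyclohept-2-en-1-one
Conditions: second-generation Grubbs catalyst (H2IMes)(PCy3)Cl2Ru=CHPh (5 mol%), CH2Cl2 (5 mM), 40 °C
Reagents that add atoms: none
Why: Ring-closing metathesis of a vinyl ketone with a vinyl group on a quaternary carbon pairs two alkenes that do not homodimerise, and the gem-dimethyl group favours closure of the seven-membered enone.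

**Step 6**
Reactants: 10 (E)-pent-3-en-2-one
Product: 11 (E)-2-(tert-butyldimethylsilyloxy)penta-1,3-diene
Conditions: TBSOTf, Et3N, Et2O, 0 °C
Reagents that add atoms: tert-butyldimethylsilyl triflate, CC(C)(C)[Si](C)(C)OS(=O)(=O)C(F)(F)F
Why: Soft enolisation of the enone at its methyl group gives the cross-conjugated 2-silyloxydiene with the (E)-propenyl geometry retained.

**Step 7**
Reactants: 9 (R)-5-(tert-butyldimethylsilyloxy)-4,4-dimethylcyclohept-2-en-1-one; 11 (E)-2-(tert-butyldimethylsilyloxy)penta-1,3-diene
Product: 12 cis-fused bicyclic adduct (six-membered ring C1–C2–C3–C4–C5–C11 fused at C4–C5 to the seven-membered ring): C10 ketone, C1=C2 TBS enol ether, 3-methyl cis to C10, H-4 and H-5 α, 7α-OTBS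
Conditions: 11 (2.5 equiv), AlBr3/AlMe3 (10:1 premix, 30 mol%), PhMe/CH2Cl2, −20 → 0 °C; pyridine quench, then aq. NaHCO3
Reagents that add atoms: none
Why: The aluminium Lewis acid binds the C10 carbonyl of 9 and lowers its LUMO, so the silyloxydiene adds in a concerted, asynchronous [4+2] in which the C11–C5 bond (nucleophilic CH2 terminus to the neopentyl β-carbon) is more advanced than C3–C4. The closest known reaction type is the mixed AlBr3/AlMe3-promoted Diels–Alder reaction of 2-silyloxydienes with hindered cycloalkenones, which returns the silyl enol ether intact. The six-membered ring C1–C2–C3–C4–C5–C11 is closed by intermolecular cycloaddition across C4=C5, both bonds forming suprafacially on each partner. C4 and C5 are therefore cis (from the cis ring alkene); their absolute sense follows from diene approach anti to the pseudo-axial C6 methyl that the pseudo-equatorial C7 silyloxy group imposes, which is the face trans to OTBS; C3 comes from the endo transition state and is erased in step 10. The step needs regioselectivity (C11 to C5, C3 to C4), secured jointly by the 2-silyloxy group and the terminal methyl of the diene, and survival of the C1 silyl enol ether, secured by the aprotic pyridine quench.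

**Step 8**
Reactants: 12 cis-fused bicyclic adduct
Product: 13 C10 enol triflate of 12 (C9=C10), other groups unchanged
Conditions: KN(SiMe3)2, THF, −78 °C; PhNTf2, −78 → 0 °C
Reagents that add atoms: N-phenylbis(trifluoromethanesulfonimide), FC(F)(F)S(=O)(=O)N(c1ccccc1)S(=O)(=O)C(F)(F)F
Why: Kinetic deprotonation of the C10 ketone occurs at the C9 methylene and not at the hindered C4 methine, and O-triflation fixes the C9=C10 regiochemistry while the C1 silyl enol ether is inert to base.

**Step 9**
Reactants: 13 C10 enol triflate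
Product: 14 bicyclic C9=C10 alkene with the C10 methyl, C1=C2 TBS enol ether and 7α-OTBS retained
Conditions: Fe(acac)3 (5 mol%), MeMgBr, THF/NMP, −30 °C
Reagents that add atoms: methylmagnesium bromide, C[Mg]Br
Why: Iron-catalysed Kumada-type coupling of an alkenyl triflate with a methyl Grignard reagent is fast at low temperature and spares silyl ethers and silyl enol ethers.

**Step 10**
Reactants: 14 bicyclic methyl alkene
Product: 15 bicyclic enone: C1 ketone, C2=C3 (3-methyl), C9=C10 (10-methyl), H-4 and H-5 α, 7α-OTBS
Conditions: Pd(OAc)2 (1.1 equiv), MeCN, rt → 40 °C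
Reagents that add atoms: none
Why: Saegusa–Ito oxidation: the C1 silyl enol ether gives a C2-bound palladium enolate whose only β-hydrogen is on C3, so the C2=C3 enone forms regiospecifically and the C3 stereocentre disappears.

**Step 11**
Reactants: 15 bicyclic enone
Product: 16 9α,10α-epoxide of 15
Conditions: mCPBA, NaHCO3, CH2Cl2, 0 °C
Reagents that add atoms: 3-chloroperbenzoic acid, OOC(=O)c1cccc(Cl)c1
Why: Prilezhaev epoxidation selects the electron-rich trisubstituted C9=C10 alkene over the enone and should occur on the α face, because the cis-fused six-membered ring screens the β face.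

**Step 12**
Reactants: 16 9α,10α-epoxide
Product: 18 tricyclic enone with the cyclobutane C4–C5–C11–C10 closed, 7-OTBS, 9-hydroxy epimeric with the target at C9; (4R,5S,7R,9S,10R,11R) in target numbering, via silyl dienol ether 17 (not isolated)
Conditions: LDA, Me3SiCl, THF, −78 °C; solvent exchange; MeAlCl2, CH2Cl2, −78 °C; aq. NaHCO3
Reagents that add atoms: none
Why: Proposed new method: kinetic α′-deprotonation gives the cross-conjugated C11=C1 silyl dienol ether; the aluminium Lewis acid then polarises the tertiary C10–O bond, and C11, held on the β face by the cis ring fusion, attacks C10 anti to the departing oxygen in a 4-exo-tet closure that fixes C10 and C11 in the only geometry the cage allows. The closest known reaction type is the Lewis-acid-promoted epoxide-initiated cyclisation terminated by a silyl enol ether (intramolecular Mukaiyama-type epoxide opening), established for five- and six-membered rings. The neutral silyl variant is chosen because loss of silicon and formation of the C1 carbonyl make the strained closure irreversible, and either C9 epimer would serve because C9 is oxidised in step 13.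

**Step 13**
Reactants: 18 tricyclic 9-alcohol
Product: 19 tricyclic 7-OTBS 1,9-dione; (4R,5S,7R,10R,11R)
Conditions: Dess–Martin periodinane, NaHCO3, CH2Cl2, rt
Reagents that add atoms: none
Why: Dess–Martin oxidation of the hindered secondary alcohol under buffered, non-basic conditions avoids β-elimination of the C7 silyl ether and removes the C9 centre so that it can be reset.

**Step 14**
Reactants: 19 tricyclic 7-OTBS 1,9-dione
Product: 20 tricyclic 7-hydroxy 1,9-dione; (4R,5S,7R,10R,11R)
Conditions: HF·pyridine, THF, 0 °C → rt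
Reagents that add atoms: none
Why: Acidic fluoride cleaves the TBS ether without the base that would trigger retro-aldol cleavage or dehydration of the β-hydroxy ketone.

**Step 15**
Reactants: 20 tricyclic 7-hydroxy 1,9-dione
Product: 21 7-O-methacryloyl 9-hydroxy enone; (4R,5S,7R,9R,10R,11R)
Conditions: methacrolein (6 equiv), SmI2 (0.3 equiv, premixed with the aldehyde), THF, −10 °C
Reagents that add atoms: methacrolein, C=C(C)C=O
Why: Evans–Tishchenko reduction: the C7 hydroxyl forms a hemiacetal with methacrolein on the trivalent samarium centre generated in the flask and delivers its hydride intramolecularly to the α face of the C9 ketone through a six-membered transition state, giving the 1,3-anti (9β) alcohol and leaving the aldehyde carbon as the methacrylate on O7.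

**Step 16**
Reactants: 21 7-O-methacryloyl 9-hydroxy enone
Product: 22 target, (4R,5S,7R,9R,10R,11R)-7-methacryloyloxy-9-isobutyryloxy tricyclic enone
Conditions: iPrCOCl, pyridine, DMAP (cat.), CH2Cl2, 0 °C → rt
Reagents that add atoms: isobutyryl chloride, CC(C)C(Cl)=O
Why: DMAP-catalysed acylation of the remaining neopentylic C9 hydroxyl is mild enough for the methacrylate and the enone.

**Compound list**
1 | methyl 4-oxobutanoate | COC(=O)CCC=O | starting material
2 | 3-methylbuta-1,2-diene | CC(C)=C=C | starting material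
3 | (3-methylbut-2-en-1-yl)bis(isopinocampheyl)borane, ligands from (+)-α-pinene | C[C@H]1[C@H](B(CC=C(C)C)[C@@H]3C[C@@H]4C[C@H]([C@H]3C)C4(C)C)C[C@@H]2C[C@H]1C2(C)C | intermediate
4 | methyl (R)-4-hydroxy-5,5-dimethylhept-6-enoate | COC(=O)CC[C@@H](O)C(C)(C)C=C | intermediate
5 | (R)-5-(2-methylbut-3-en-2-yl)dihydrofuran-2(3H)-one | O=C1CC[C@H](C(C)(C)C=C)O1 | intermediate
6 | (R)-4-hydroxy-N-methoxy-N,5,5-trimethylhept-6-enamide | CON(C)C(=O)CC[C@@H](O)C(C)(C)C=C | intermediate
7 | (R)-4-(tert-butyldimethylsilyloxy)-N-methoxy-N,5,5-trimethylhept-6-enamide | CON(C)C(=O)CC[C@@H](O[Si](C)(C)C(C)(C)C)C(C)(C)C=C | intermediate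
8 | (R)-6-(tert-butyldimethylsilyloxy)-7,7-dimethylnona-1,8-dien-3-one | C=CC(=O)CC[C@@H](O[Si](C)(C)C(C)(C)C)C(C)(C)C=C | intermediate
9 | (R)-5-(tert-butyldimethylsilyloxy)-4,4-dimethylcyclohept-2-en-1-one | O=C1C=CC(C)(C)[C@H](O[Si](C)(C)C(C)(C)C)CC1 | intermediate
10 | (E)-pent-3-en-2-one | C/C=C/C(C)=O | starting material
11 | (E)-2-(tert-butyldimethylsilyloxy)penta-1,3-diene | C=C(O[Si](C)(C)C(C)(C)C)/C=C/C | intermediate
12 | cis-fused bicyclic adduct: C10 ketone, C1=C2 TBS enol ether, 3-methyl cis to C10, H-4/H-5 α, 7α-OTBS | C1(O[Si](C)(C)C(C)(C)C)=C[C@H](C)[C@H]2[C@@H](C1)C(C)(C)[C@H](O[Si](C)(C)C(C)(C)C)CCC2=O | intermediate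
13 | C10 enol triflate of 12 (C9=C10) | C1(O[Si](C)(C)C(C)(C)C)=C[C@H](C)[C@H]2[C@@H](C1)C(C)(C)[C@H](O[Si](C)(C)C(C)(C)C)CC=C2OS(=O)(=O)C(F)(F)F | intermediate
14 | bicyclic C9=C10 alkene with 10-methyl, C1=C2 TBS enol ether, 7α-OTBS | C1(O[Si](C)(C)C(C)(C)C)=C[C@H](C)[C@H]2[C@@H](C1)C(C)(C)[C@H](O[Si](C)(C)C(C)(C)C)CC=C2C | intermediate
15 | bicyclic enone: C1 ketone, C2=C3, C9=C10, H-4/H-5 α, 7α-OTBS | O=C1C=C(C)[C@H]2[C@@H](C1)C(C)(C)[C@H](O[Si](C)(C)C(C)(C)C)CC=C2C | intermediate
16 | 9α,10α-epoxide of 15 | O=C1C=C(C)[C@H]2[C@@H](C1)C(C)(C)[C@H](O[Si](C)(C)C(C)(C)C)C[C@@H]3O[C@@]32C | intermediate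
17 | C1 trimethylsilyl dienol ether of 16 (C11=C1, C2=C3) | C[Si](C)(C)OC1=C[C@H]2C(C)(C)[C@H](O[Si](C)(C)C(C)(C)C)C[C@@H]3O[C@]3(C)[C@H]2C(C)=C1 | intermediate
18 | tricyclic enone, 7-OTBS, 9-hydroxy (9-epi); (4R,5S,7R,9S,10R,11R) | CC(C)(C)[Si](C)(C)O[C@@H]1C[C@H](O)[C@@]2(C)[C@@H]3C(=O)C=C(C)[C@H]2[C@@H]3C1(C)C | intermediate
19 | tricyclic 7-OTBS 1,9-dione; (4R,5S,7R,10R,11R) | CC(C)(C)[Si](C)(C)O[C@@H]1CC(=O)[C@@]2(C)[C@@H]3C(=O)C=C(C)[C@H]2[C@@H]3C1(C)C | intermediate
20 | tricyclic 7-hydroxy 1,9-dione; (4R,5S,7R,10R,11R) | O[C@@H]1CC(=O)[C@@]2(C)[C@@H]3C(=O)C=C(C)[C@H]2[C@@H]3C1(C)C | intermediate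
21 | 7-O-methacryloyl 9-hydroxy enone; (4R,5S,7R,9R,10R,11R) | C=C(C)C(=O)O[C@@H]1C[C@@H](O)[C@@]2(C)[C@@H]3C(=O)C=C(C)[C@H]2[C@@H]3C1(C)C | intermediate
22 | target CNP0214356.1; (4R,5S,7R,9R,10R,11R) | C=C(C)C(=O)O[C@@H]1C[C@@H](OC(=O)C(C)C)[C@@]2(C)[C@@H]3C(=O)C=C(C)[C@H]2[C@@H]3C1(C)C | target

**Total steps:** 16. **Longest linear sequence:** 15 (steps 1–5 and 7–16; step 6 is the one-step diene branch).

**Steps most likely to fail**

Step 12. The ionising C10–O bond may collapse by 1,2-hydride shift from C9 (Meinwald rearrangement) or by loss of the C4 proton before the strained four-membered transition state is reached. The fallback replaces the cationic closure by an anionic one with a carbanion basic enough to make the closure downhill. Epoxy enone 16 is condensed with 1,1-dimethylhydrazine (AcOH cat., EtOH) to the N,N-dimethylhydrazone of 16, F1. LDA (THF, −78 → 0 °C) generates the α′ aza-enolate at C11, which opens the epoxide at C10 with inversion in a Stork-type 4-exo-tet alkylation of a metalated hydrazone, giving the tricyclic hydroxy hydrazone F2. Two-phase hydrolysis with aqueous oxalic acid returns alcohol 18.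

Step 7. The cycloaddition may be too slow at the neopentyl C5, so that the aluminium Lewis acid cleaves the silyl enol ether or erodes facial discrimination. The fallback forms the two bonds one after the other. Mukaiyama–Michael addition of 11 (through C11) to enone 9 under catalysis by tert-butyldimethylsilyl triflimide (from HNTf2, CH2Cl2, −78 °C) has an open transition state that tolerates the β-branching, and gives the open-chain C10 silyl enol ether with a pendant (E)-enone, F3. Intramolecular Mukaiyama–Michael addition of C4 to C3 (EtAlCl2, CH2Cl2, −78 → −20 °C), with silyl transfer to O1, closes the six-membered ring and rejoins the route at 12.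

Step 15. Methacrolein may oligomerise or add the C7 alkoxide in a conjugate sense faster than the hindered hemiacetal forms and transfers hydride, leaving ketone 20 unreduced. The fallback uses a non-enolisable aromatic aldehyde and exchanges the ester afterwards. Evans–Tishchenko reduction of 20 with 4-nitrobenzaldehyde (SmI2 cat., THF, −10 °C) gives the 7-O-(4-nitrobenzoyl) 9-hydroxy enone F4. Isobutyryl chloride, pyridine and DMAP give the mixed diester F5. The activated aryl ester is cleaved selectively (K2CO3, MeOH, 0 °C) to the 7-hydroxy 9-isobutyrate F6, and methacryloyl chloride with Et3N and DMAP then gives 22.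

**Further compounds**
F1 | step 12 | N,N-dimethylhydrazone of epoxy enone 16 | CN(C)N=C1C=C(C)[C@H]2[C@@H](C1)C(C)(C)[C@H](O[Si](C)(C)C(C)(C)C)C[C@@H]3O[C@@]32C
F2 | step 12 | N,N-dimethylhydrazone of tricyclic alcohol 18 | CC(C)(C)[Si](C)(C)O[C@@H]1C[C@H](O)[C@@]2(C)[C@@H]3C(=NN(C)C)C=C(C)[C@H]2[C@@H]3C1(C)C
F3 | step 7 | open-chain Michael adduct: cycloheptene C10 TBS enol ether (C4=C10) carrying the (E)-2-oxopent-3-enyl chain on C5, 7-OTBS | C/C=C/C(=O)C[C@@H]1C=C(O[Si](C)(C)C(C)(C)C)CC[C@@H](O[Si](C)(C)C(C)(C)C)C1(C)C
F4 | step 15 | 7-O-(4-nitrobenzoyl) 9-hydroxy tricyclic enone | O=C(O[C@@H]1C[C@@H](O)[C@@]2(C)[C@@H]3C(=O)C=C(C)[C@H]2[C@@H]3C1(C)C)c1ccc(cc1)[N+](=O)[O-]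
F5 | step 15 | 7-O-(4-nitrobenzoyl) 9-O-isobutyryl tricyclic enone | O=C(O[C@@H]1C[C@@H](OC(=O)C(C)C)[C@@]2(C)[C@@H]3C(=O)C=C(C)[C@H]2[C@@H]3C1(C)C)c1ccc(cc1)[N+](=O)[O-]
F6 | step 15 | 7-hydroxy 9-O-isobutyryl tricyclic enone | O[C@@H]1C[C@@H](OC(=O)C(C)C)[C@@]2(C)[C@@H]3C(=O)C=C(C)[C@H]2[C@@H]3C1(C)C
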